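**Plan**
1. Retrosynthetic cuts: first the benzyl ether on O-4. Then, in both trione rings at once (ring atoms: Ca bears the CH(iPr)Ar arm, then Cb(=O), Cc(Me2), Cd(=O), Ce(Me2), Cf(OH)), the bonds Cb–Cc and Cd–Ce; this frees Cc–Cd as dimethylketene and leaves Cb–Ca–Cf–Ce as a 3-isobutyryl δ-lactone. Then the two isobutyryl groups, and last the two lactone rings.
2. Enabling feature: Cc(Me2)–Cd(=O) is a ketene unit flanked by carbons that cannot enolise. Cb, Ca, the benzylic CH, two arene carbons and the ortho phenol oxygen (O-2 or O-6) form a six-membered ring, so Cb can be stored as an aryl δ-lactone that activates it and returns the phenol when the carbocycle closes.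
3. Forward order: phloroglucinol → C-acylation → 4-O-benzylation → both δ-lactone rings fused to the arene in one asymmetric step (tricyclic pyrano[3,2-g]chromene-2,8-dione) → aryl ketone masked as silyl enol ether → 3,7-diacylation → two-fold dianion/dimethylketene annulation that turns both lactone rings into the two trione rings (the mask falls in the work-up) → hydrogenolysis.
4. Stereochemistry: both (R) benzylic centres are set in step 3 by a chiral N-heterocyclic carbene catalyst. Afterwards their C–H is never α to a carbonyl, so the strong-base steps and the neutral last step should not epimerise them.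

Key step: step 7

Remark: both benzylic centres of the target are R (trione carbon > arene carbon > isopropyl > H), i.e. the C2-symmetric isomer, not the meso form. Steps 3, 5 and 7 are two-directional: each takes up two molecules of its building block, one per arm. The first molecule is the numbered reactant and the second is entered under "Reagents that add atoms". The half-reacted species are the same reaction taken halfway and are not counted as separate compounds.

Step 1
Reactants: 1 phloroglucinol (benzene-1,3,5-triol); 2 isobutyryl chloride (2-methylpropanoyl chloride)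
Product: 3 2-methyl-1-(2,4,6-trihydroxyphenyl)propan-1-one
Conditions: AlCl3 (3 equiv), PhNO2/CH2Cl2, 0 °C → 40 °C; aq. HCl
Reagents that add atoms: none
Why: Friedel–Crafts acylation of a very electron-rich arene, which should stop after one acyl group because the ketone, hydrogen-bonded to both ortho hydroxyls, deactivates the ring.

Step 2
Reactants: 3 2-methyl-1-(2,4,6-trihydroxyphenyl)propan-1-one
Product: 4 1-[4-(benzyloxy)-2,6-dihydroxyphenyl]-2-methylpropan-1-one
Conditions: BnBr (1.0 equiv), K2CO3 (1.1 equiv), acetone, rt
Reagents that add atoms: benzyl bromide, BrCc1ccccc1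
Why: Williamson ether synthesis that should select the para hydroxyl, the most acidic one and the only one not tied to the ketone by a hydrogen bond, so that O-2 and O-6 stay free and C-3 and C-5 remain the only open ring positions.

Step 3
Reactants: 4 1-[4-(benzyloxy)-2,6-dihydroxyphenyl]-2-methylpropan-1-one; 5 (E)-4-methylpent-2-enal (two molecules are incorporated, one at C-3 and one at C-5 of the arene)
Product: 6 (4R,6R)-5-(benzyloxy)-10-(2-methylpropanoyl)-4,6-di(propan-2-yl)-3,4,6,7-tetrahydro-2H,8H-pyrano[3,2-g]chromene-2,8-dione (the bis-δ-lactone)
Conditions: 5 (2.6 equiv), cis-2-mesityl-4,5a,6,10b-tetrahydroindeno[2,1-b][1,2,4]triazolo[4,3-d][1,4]oxazin-2-ium chloride (20 mol %, the enantiomer that furnishes (4R,6R)-6), iPr2NEt (20 mol %), 3,3',5,5'-tetra-tert-butyl-4,4'-diphenoquinone (2.4 equiv), toluene, rt; chromatographic removal of the meso isomer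
Reagents that add atoms: (E)-4-methylpent-2-enal (second molecule of 5), CC(C)/C=C/C=O
Why: Oxidative N-heterocyclic carbene catalysed [3+3] annulation (Friedel–Crafts-type Michael addition then lactonisation): each enal is oxidised on the catalyst to an α,β-unsaturated acyl azolium, C-3 and then C-5 of the arene add to the Si face of its β-carbon (giving R at each new centre; the choice of catalyst antipode is to be confirmed on the first run) and the neighbouring hydroxyl closes the δ-lactone, while two independent catalyst-controlled events should turn most of the minor enantiomer into the separable meso isomer.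

Step 4
Reactants: 6 the bis-δ-lactone
Product: 7 (4R,6R)-5-(benzyloxy)-10-{1-[(tert-butyldimethylsilyl)oxy]-2-methylprop-1-en-1-yl}-4,6-di(propan-2-yl)-3,4,6,7-tetrahydro-2H,8H-pyrano[3,2-g]chromene-2,8-dione
Conditions: TBSOTf (3 equiv), Et3N (5 equiv), CH2Cl2, 0 °C → rt; aq. NaHCO3
Reagents that add atoms: tert-butyldimethylsilyl trifluoromethanesulfonate, CC(C)(C)[Si](C)(C)OS(=O)(=O)C(F)(F)F
Why: Soft enolisation (O-silylation of the ketone, then deprotonation by Et3N) should give the tetrasubstituted silyl enol ether without a free enolate ever forming, which removes the only other enolisable C–H before the strong-base steps (an enolate next to the two aryl-ester oxygens would undergo Baker–Venkataraman-type acyl transfer), and any lactone ketene acetal reverts on aqueous work-up.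

Step 5
Reactants: 7 the silyl enol ether bis-lactone; 2 isobutyryl chloride (two molecules are incorporated, one at C-3 and one at C-7)
Product: 8 (3R,4S,6S,7R)-5-(benzyloxy)-10-{1-[(tert-butyldimethylsilyl)oxy]-2-methylprop-1-en-1-yl}-3,7-bis(2-methylpropanoyl)-4,6-di(propan-2-yl)-3,4,6,7-tetrahydro-2H,8H-pyrano[3,2-g]chromene-2,8-dione (3,4-trans and 6,7-trans)
Conditions: LiN(SiMe3)2 (4.4 equiv), THF, −78 °C; 2 (2.2 equiv), −78 °C; AcOH quench
Reagents that add atoms: isobutyryl chloride (second molecule of 2), CC(C)C(Cl)=O
Why: Two-fold Claisen-type C-acylation of the lithium lactone enolates, the second equivalent of base per ring taking up the more acidic β-keto lactone as it forms; each acyl group should enter anti to the neighbouring isopropyl group, a configuration of no consequence because C-3 and C-7 become sp2 in step 7.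

Step 6
Reactants: 9 2-bromo-2-methylpropanoyl bromide
Product: 10 dimethylketene (2-methylprop-1-en-1-one)
Conditions: Zn dust, EtOAc, reduced pressure, N2; fractional redistillation (bp 34 °C), taken up in THF and used at once with strict exclusion of O2
Reagents that add atoms: none
Why: Reductive 1,2-elimination (zinc dehalogenation) of an α-bromoacyl bromide, the standard laboratory preparation of this ketene.

Step 7
Reactants: 8 the bis(3-isobutyryl) lactone; 10 dimethylketene (two molecules are incorporated, one per lactone ring)
Product: 13 (R,R)-4-O-benzyl-myrtucommulone A, via acyclic bis-diketone adduct 11 (not isolated), via cyclised silyl enol ether 12 (not isolated)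
Conditions: LiN(iPr)2 (4.2 equiv), THF, −78 → −20 °C; 10 (2.2 equiv), THF, slow addition at −78 °C, then → 0 °C; then 1 M HCl, THF, rt
Reagents that add atoms: dimethylketene (second molecule of 10), CC(C)=C=O
Why: Proposed new method: a formal [4+2] annulation of a 1,3-dicarbonyl α,γ-dianion with a ketene, in which LiN(iPr)2 removes H-3/H-7 and then the isobutyryl methine of each arm, the γ-carbanion adds to the carbonyl carbon of one molecule of dimethylketene (bond Ce–Cd), and the tetrasubstituted ketone enolate so formed attacks the lactone carbonyl with loss of the aryloxide (directly, or through the acylketene that an aryl β-keto ester enolate can form by E1cB), which makes bond Cc–Cb and turns each δ-lactone into a carbocyclic trione. The closest known reaction types are the γ-acylation of β-keto ester dianions, the Dieckmann-type closure of δ-keto esters to cyclohexane-1,3-diones and the base-induced trimerisation of dimethylketene to hexamethylcyclohexane-1,3,5-trione. Each ring closes in the 6-(enolendo)-exo-trig mode, helped by the two gem-dimethyl groups. No new stereocentre arises: C-3/C-7 become sp2 and the two benzylic centres keep their configuration because their C–H is not α to any carbonyl. The step needs C- rather than O-acylation and ring closure rather than ketene oligomerisation; the carbanion character of the dianion terminus, lithium in THF, slow addition of just one equivalent of ketene per arm at −78 °C and the downhill intramolecular closure to a stabilised trione enolate plus phenoxide should secure this. The silyl enol ether, which keeps the aryl ketone from enolising and attacking the neighbouring lactones, is hydrolysed by the dilute acid of the work-up.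

Step 8
Reactants: 13 (R,R)-4-O-benzyl-myrtucommulone A
Product: 14 myrtucommulone A, (R,R) enantiomer
Conditions: H2 (1 atm), Pd/C (10 wt %), EtOAc, rt
Reagents that add atoms: none
Why: Hydrogenolysis of the benzyl aryl ether under neutral conditions, which should leave the enolised triones, the hydrogen-bonded aryl ketone and both benzylic centres untouched.

**Compound list**
1 | phloroglucinol | Oc1cc(O)cc(O)c1 | starting material
2 | isobutyryl chloride | CC(C)C(Cl)=O | starting material
3 | 2-methyl-1-(2,4,6-trihydroxyphenyl)propan-1-one | CC(C)C(=O)c1c(O)cc(O)cc1O | intermediate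
4 | 1-[4-(benzyloxy)-2,6-dihydroxyphenyl]-2-methylpropan-1-one | CC(C)C(=O)c1c(O)cc(OCc2ccccc2)cc1O | intermediate
5 | (E)-4-methylpent-2-enal | CC(C)/C=C/C=O | starting material
6 | (4R,6R)-5-(benzyloxy)-10-(2-methylpropanoyl)-4,6-di(propan-2-yl)-3,4,6,7-tetrahydro-2H,8H-pyrano[3,2-g]chromene-2,8-dione | CC(C)C(=O)c1c2OC(=O)C[C@H](C(C)C)c2c(OCc2ccccc2)c2[C@@H](C(C)C)CC(=O)Oc12 | intermediate
7 | 6 with the aryl ketone as its tert-butyldimethylsilyl enol ether (10-{1-[(tert-butyldimethylsilyl)oxy]-2-methylprop-1-en-1-yl}) | CC(C)=C(O[Si](C)(C)C(C)(C)C)c1c2OC(=O)C[C@H](C(C)C)c2c(OCc2ccccc2)c2[C@@H](C(C)C)CC(=O)Oc12 | intermediate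
8 | (3R,4S,6S,7R)-3,7-bis(2-methylpropanoyl) derivative of 7 (3,4-trans, 6,7-trans; C-3/C-7 epimerisable) | CC(C)=C(O[Si](C)(C)C(C)(C)C)c1c2OC(=O)[C@@H](C(=O)C(C)C)[C@H](C(C)C)c2c(OCc2ccccc2)c2[C@@H](C(C)C)[C@H](C(=O)C(C)C)C(=O)Oc12 | intermediate
9 | 2-bromo-2-methylpropanoyl bromide | CC(C)(Br)C(Br)=O | starting material
10 | dimethylketene | CC(C)=C=O | intermediate
11 | 3,7-bis(2,2,4-trimethyl-3-oxopentanoyl) analogue of 8 (present in the flask as its tetralithium enolate; written in the neutral keto form) | CC(C)=C(O[Si](C)(C)C(C)(C)C)c1c2OC(=O)[C@@H](C(=O)C(C)(C)C(=O)C(C)C)[C@H](C(C)C)c2c(OCc2ccccc2)c2[C@@H](C(C)C)[C@H](C(=O)C(C)(C)C(=O)C(C)C)C(=O)Oc12 | intermediate (not isolated)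
12 | (R,R)-4-O-benzyl-myrtucommulone A in which the aryl isobutyryl group is the 1-[(tert-butyldimethylsilyl)oxy]-2-methylprop-1-enyl group | CC(C)=C(O[Si](C)(C)C(C)(C)C)c1c(O)c([C@H](C2=C(O)C(C)(C)C(=O)C(C)(C)C2=O)C(C)C)c(OCc2ccccc2)c([C@H](C2=C(O)C(C)(C)C(=O)C(C)(C)C2=O)C(C)C)c1O | intermediate (not isolated)
13 | (R,R)-4-O-benzyl-myrtucommulone A (benzyl ether of the phenol between the two arms, para to the isobutyryl group) | CC(C)C(=O)c1c(O)c([C@H](C2=C(O)C(C)(C)C(=O)C(C)(C)C2=O)C(C)C)c(OCc2ccccc2)c([C@H](C2=C(O)C(C)(C)C(=O)C(C)(C)C2=O)C(C)C)c1O | intermediate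
14 | myrtucommulone A, (R,R) | CC(C)C(=O)c1c(O)c([C@H](C2=C(O)C(C)(C)C(=O)C(C)(C)C2=O)C(C)C)c(O)c([C@H](C2=C(O)C(C)(C)C(=O)C(C)(C)C2=O)C(C)C)c1O | target

**Count**
Total: 8 steps. Longest linear sequence: 7 steps (1, 2, 3, 4, 5, 7, 8); step 6 is a one-step side branch.

**Steps most likely to fail**

Step 7 (the labelled step). Processes at risk: O-acylation of the dianion; uptake of further ketene by the intermediate ketone enolate before it closes the ring (oligomerisation); incomplete second deprotonation at the crowded methine; opening of the lactone enolate to an acylketene that diisopropylamine traps. The fallback uses known chemistry, sets out from 8 and comes back at 13, and makes the two bonds of each ring in two separate operations. The tetra-anion of 8 (LiN(iPr)2, THF) is acylated at both γ-carbons with N-methoxy-N-methylisobutyramide (Claisen-type acylation of β-keto ester dianions; the chelated tetrahedral adduct cannot react twice), and the bis-diketo lactone 11 is isolated after buffered work-up. Renewed double deprotonation of each arm of 11 (LiN(iPr)2, THF, −78 → 0 °C; H-3/H-7 and the terminal isobutyryl CH) then effects the Dieckmann-type closure to 12, which dilute HCl converts into 13 as in the route. No compound outside the list is made: none F0.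

Step 3. Processes at risk: poor facial selectivity in the second, more crowded annulation; arrest at O-acylation or at the mono-lactone because the hydrogen-bonded phenol is a weak nucleophile. The fallback sets out from 4 and comes back at 6, and sets the centres by hydride delivery instead of C–C bond formation. Two-fold hydroarylation/lactonisation of 4 with ethyl 4-methylpent-2-ynoate (Pd(OAc)2 cat., CF3CO2H/CH2Cl2, rt) should give the bis-coumarin 5-(benzyloxy)-10-(2-methylpropanoyl)-4,6-di(propan-2-yl)-2H,8H-pyrano[3,2-g]chromene-2,8-dione F1. Asymmetric conjugate reduction of both coumarin C=C bonds with ligated copper hydride (Cu(OAc)2, (R)-DTBM-SEGPHOS, diethoxymethylsilane, tBuOH, toluene; ligand antipode chosen to give R) would then return to 6; the di-ortho-substituted aryl ketone is expected to react much more slowly.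

Step 5. Processes at risk: O-acylation of the enolate; fragmentation of the aryl-ester enolate to a ketene and phenoxide above −78 °C; incomplete acylation of the second lactone. The fallback sets out from 7 and comes back at 8 by aldol addition and oxidation. The bis-enolate of 7 (LiN(SiMe3)2, THF, −78 °C) is added to isobutyraldehyde to give the bis-aldol, the 3,7-bis(1-hydroxy-2-methylpropyl) analogue of 8 F2 (3,4-trans and 6,7-trans, mixture of carbinol epimers). Oxidation with Dess–Martin periodinane (NaHCO3, CH2Cl2, rt) then gives 8.

**Further compounds**
F0 | step 7 | none | none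
F1 | step 3 | 5-(benzyloxy)-10-(2-methylpropanoyl)-4,6-di(propan-2-yl)-2H,8H-pyrano[3,2-g]chromene-2,8-dione | CC(C)C(=O)c1c2OC(=O)C=C(C(C)C)c2c(OCc2ccccc2)c2C(C(C)C)=CC(=O)Oc12
F2 | step 5 | (3R,4S,6S,7R)-5-(benzyloxy)-10-{1-[(tert-butyldimethylsilyl)oxy]-2-methylprop-1-en-1-yl}-3,7-bis(1-hydroxy-2-methylpropyl)-4,6-di(propan-2-yl)-3,4,6,7-tetrahydro-2H,8H-pyrano[3,2-g]chromene-2,8-dione (carbinol centres unspecified) | CC(C)=C(O[Si](C)(C)C(C)(C)C)c1c2OC(=O)[C@@H](C(O)C(C)C)[C@H](C(C)C)c2c(OCc2ccccc2)c2[C@@H](C(C)C)[C@H](C(O)C(C)C)C(=O)Oc12
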